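A smaller charge of substrate than in the gamma run (1.8 M against 2.5 M) raises a first question: does the percentage of target rise in proportion, or does the target concentration stay put?

the same everywhere: gas phase 200 mM (held)
- gamma: substrate 2.5 M; run made earlier
- flask: substrate 1.8 M; time 8.0 d

- gamma (time / d: target / %): 0.500: 4.3; 1.67: 13.9; 2.50: 17.6; 4.00: 22.1; 6.00: 25.4; 8.00: 26.1; 10.0: 26.9

(each reading ± 0.3 percentage points)

- percent here means substrate units held: one self-condensation product counts as two
- at the start none of the gas is dissolved
- the analysis behind the earlier runs scatters by 0.3 percentage points, standard deviation
- on the list of suspects stand: gas phase <-> dissolved gas; substrate + dissolved gas -> target; 2 substrate -> self-condensation product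

- the target standing at 8.0 d, as a percentage of the substrate charged
- the change that raises the amount of target at 8.0 d, in percent of the substrate charged most ("none" if none brings more than 2 percentage points) (oak / larch / none)
- amount of target at 8.0 d, in percent of the substrate charged, after larch

- oak: doubling the transfer coefficient of the gas phase, all else as stated
- larch: doubling the saturation concentration of gas phase, all else as stated

I solved the flask at both ends and joined them. At the early end, the gamma reading at 1.67 d gave a climb r of 0.208 M/d, and I assumed the same climb in this flask, with the gas phase held as before. At the late end, the last gamma reading gave a plateau of 0.673 M of target. The suspected self-condensation goes with the square of substrate, the limiting reagent, and the target step with its first power; as an assumption of my own, I took that plateau, in concentration, to change little with the charge. On 1.8 M it is 37.4%.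

How near the plateau is the flask at 8.0 d? Dividing plateau by climb gives the joining time τ, 3.23 d, and I let the target approach the plateau exponentially with it. The asked time is 2.48 τ, so I reckoned 91.6% of the plateau reached, which is 34.2%.

That leaves a gap of 3.1 percentage points, just over the margin of 2 points, and I expected oak to gain about that much. I expected larch to raise the plateau itself and chose it, without a figure of my own for it.

The forecast gave 34.5%, chose larch and put it at 46%, reasoning that “Doubling saturation doubles both the transfer ceiling and the tail rate”.

The flask gave 33.0%, and larch gave 46.5%, a gain of 14 points against 3.7 points for oak. Left until 80.0 d, the flask stands at 34.8%, so at 8.0 d it had reached 94.8% of that value, where τ had given 91.6%.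

    gas phase ⇌ dissolved gas, rate k1*(csat - [dissolved gas]) (kL = 0.00263 /min)
    substrate + dissolved gas → target (k = 0.00121 /M/min)
    2 substrate → self-condensation product (k = 2.24 × 10⁻⁴ /M/min)

The neighbouring flask is the same flask read at 50 h. There τ gives 17.8%, and the computed result is 19.5%.

All runs are calculated with made-up constants, and the scatter is random.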